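**Retrosynthetic overview**

- The strategy rests on the cyclohexene numbered C1 (quaternary: CH3 and styryl), C2 (H and coumarin-8-yl), C3=C4(CH3), C5, C6. The styryl carbon on C1 and the aryl group on C2 are cis, so methyl is trans to aryl. The ring therefore maps onto a (Z)-2-methyl-3-arylacrolein (formyl cis to aryl), not the E isomer, and its alkene lies one position away from where an isoprene-type diene would leave it (C4=C5).
- Disconnections: the aryl–CH= bond of the styryl unit (Mizoroki–Heck with 8-iodo-7-methoxycoumarin 3), the vinyl group from a C1 formyl group (Wittig), and the C3=C4 alkene from a C3 allylsilane (protodesilylation with allyl shift). The cyclohexene is then cut across C1–C6 and C2–C3 into Z-enal 9 and (E)-1-silyl-2-methylbutadiene 12 (Diels–Alder).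
- Enal 9 comes from umbelliferone through iodide 3 (also the Heck partner), its pinacol boronate 4, Suzuki coupling with (Z)-3-iodo-2-methylprop-2-en-1-ol (geometry from anti carbomagnesiation of propargyl alcohol) and MnO2 oxidation. Diene 12 comes from 3-methyl-3-sulfolene by C2 silylation and cheletropic loss of SO2.
- Ring order: both coumarin bicycles are bought in with umbelliferone; the cyclohexene is the only ring formed, in step 9.

Key step: step 9

Assumption: the oxazaborolidinium catalyst is taken to follow its usual formyl C–H···O model with this Z-enal. The (S)-prolinol-derived catalyst is written; the required sense is diene addition to the Re face at both alkene carbons of 9, and the mirror-image catalyst would be used if the first adduct proved to be the antipode.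

**Route**

Step 1
Reactants: 1 umbelliferone (7-hydroxy-2H-chromen-2-one)
Product: 2 7-hydroxy-8-iodo-2H-chromen-2-one
Conditions: I2 (1 equiv), KI, 20% aq. NH3, 0 °C to rt; then dilute H2SO4
Reagents that add atoms: iodine, II
Why: Electrophilic aromatic iodination of the phenolate should go to C8, the ortho position between the 7-oxygen and the ring oxygen that also takes formyl and aminomethyl electrophiles in this series, and one equivalent of iodine limits 6,8-di-iodination.

Step 2
Reactants: 2 7-hydroxy-8-iodo-2H-chromen-2-one
Product: 3 8-iodo-7-methoxy-2H-chromen-2-one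
Conditions: MeI, K2CO3, acetone, reflux
Reagents that add atoms: iodomethane, CI
Why: Williamson O-methylation of the acidic 7-phenol with carbonate in acetone should leave the lactone and the aryl iodide untouched.

Step 3
Reactants: 3 8-iodo-7-methoxy-2H-chromen-2-one
Product: 4 7-methoxy-8-(4,4,5,5-tetramethyl-1,3,2-dioxaborolan-2-yl)-2H-chromen-2-one
Conditions: B2pin2, KOAc, PdCl2(dppf) (5 mol%; dppf = 1,1'-bis(diphenylphosphino)ferrocene), 1,4-dioxane, 90 °C
Reagents that add atoms: bis(pinacolato)diboron, CC1(C)OB(OC1(C)C)B1OC(C)(C)C(C)(C)O1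
Why: Miyaura borylation of the aryl iodide with acetate as the base should neither open the lactone nor promote homocoupling.

Step 4
Reactants: 5 prop-2-yn-1-ol
Product: 7 (Z)-3-iodo-2-methylprop-2-en-1-ol, via 4-methyl-2,5-dihydro-1,2-oxamagnesole 6 (not isolated)
Conditions: MeMgBr (3 equiv), CuI (10 mol%), Et2O–THF, −10 °C to rt; then I2, −10 °C; aq. NH4Cl/Na2S2O3
Reagents that add atoms: methylmagnesium bromide, C[Mg]Br; iodine, II
Why: Copper-catalysed anti carbomagnesiation of the propargylic alkoxide places methyl on C2 and magnesium on C3 inside a five-membered chelate, so iodinolysis with retention should fix iodine cis to CH2OH (Z).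

Step 5
Reactants: 4 7-methoxy-8-(4,4,5,5-tetramethyl-1,3,2-dioxaborolan-2-yl)-2H-chromen-2-one; 7 (Z)-3-iodo-2-methylprop-2-en-1-ol
Product: 8 8-[(Z)-3-hydroxy-2-methylprop-1-en-1-yl]-7-methoxy-2H-chromen-2-one
Conditions: Pd(OAc)2 (5 mol%), SPhos (2-dicyclohexylphosphino-2',6'-dimethoxybiphenyl, 10 mol%), K3PO4, 1,4-dioxane–H2O, 60 °C; dilute HCl work-up
Reagents that add atoms: none
Why: Suzuki–Miyaura coupling proceeds with retention of the alkenyl iodide geometry, the dialkylbiarylphosphine suits the di-ortho-substituted boronate, and the acidic work-up should close any lactone opened by the base.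

Step 6
Reactants: 8 8-[(Z)-3-hydroxy-2-methylprop-1-en-1-yl]-7-methoxy-2H-chromen-2-one
Product: 9 (Z)-3-(7-methoxy-2-oxo-2H-chromen-8-yl)-2-methylprop-2-enal
Conditions: activated MnO2 (excess), CH2Cl2, rt, dark; filtered and used at once
Reagents that add atoms: none
Why: Heterogeneous allylic oxidation with MnO2 is neutral, so the aldehyde should form without the acid, base or light that would equilibrate the Z-enal to its E isomer.

Step 7
Reactants: 10 3-methyl-2,5-dihydrothiophene 1,1-dioxide (3-methyl-3-sulfolene)
Product: 11 3-methyl-2-(trimethylsilyl)-2,5-dihydrothiophene 1,1-dioxide (racemic)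
Conditions: LiN(SiMe3)2 (1.1 equiv) added to 10 and Me3SiCl (1.2 equiv), THF, −78 °C
Reagents that add atoms: chlorotrimethylsilane, C[Si](C)(C)Cl
Why: Deprotonation α to the sulfone should favour C2, whose allyl anion puts charge on secondary C4 and not on tertiary C3 (the site at which this sulfolene is alkylated), and in situ C-silylation traps the anion before it can ring-open.

Step 8
Reactants: 11 3-methyl-2-(trimethylsilyl)-2,5-dihydrothiophene 1,1-dioxide
Product: 12 (E)-trimethyl(2-methylbuta-1,3-dien-1-yl)silane
Conditions: neat, NaHCO3 (trace), 120–130 °C, diene distilled out as it forms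
Reagents that add atoms: none
Why: Thermal cheletropic extrusion of SO2 from a 3-sulfolene is suprafacial and turns the C2 substituent outward, so the silyl group should end up trans to the vinyl group (E).

Step 9
Reactants: 9 (Z)-3-(7-methoxy-2-oxo-2H-chromen-8-yl)-2-methylprop-2-enal; 12 (E)-trimethyl(2-methylbuta-1,3-dien-1-yl)silane
Product: 13 (1R,2R,3R)-2-(7-methoxy-2-oxo-2H-chromen-8-yl)-1,4-dimethyl-3-(trimethylsilyl)cyclohex-4-ene-1-carbaldehyde (overview numbering; formyl, aryl and silyl mutually cis; the C3 epimer would serve equally)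
Conditions: (S)-3,3-diphenyl-1-(2-methylphenyl)tetrahydro-1H,3H-pyrrolo[1,2-c][1,3,2]oxazaborole (20 mol%), Tf2NH (18 mol%), 12 (3 equiv), CH2Cl2, −40 to 0 °C
Reagents that add atoms: none
Why: The protonated oxazaborolidine binds the formyl oxygen of 9 (boron anti to the α-carbon, formyl C–H held by the ring oxygen), lowers the enal LUMO and screens one alkene face, and a concerted, asynchronous Diels–Alder reaction with 12 follows, the closest known reaction type being the cationic-oxazaborolidine-catalysed cycloaddition of α-substituted and α,β-disubstituted enals with acyclic dienes. The cyclohexene, the only ring formed, closes by intermolecular suprafacial [4+2] addition in which the silyl-bearing diene terminus bonds to the aryl-bearing β-carbon (C2–C3) and the CH2 terminus to the α-carbon (C1–C6). C1 and C2 are set relative to each other by the Z geometry of 9, which is carried over so that formyl and aryl end up cis and methyl trans to aryl, and in the absolute sense by the catalyst, which must direct the diene to the Re face at both alkene carbons; C3 follows from the formyl-endo approach of the E silyl diene and is of no consequence because step 10 erases it. The regiochemistry needs the larger HOMO coefficient at the silyl-bearing terminus, which the 2-methyl group and the β-silicon stabilisation of the developing allyl cation both provide, matched to the larger LUMO coefficient at the β-carbon of the enal. The step also needs the Z geometry to survive Lewis acid activation, for which the di-ortho-substituted aryl group, twisted out of conjugation, gives little benzylic stabilisation to a rotating C=C bond, and it needs the enal to outcompete the coumarin C3=C4 bond, which has no aldehyde activator. The slight deficit of Tf2NH leaves no free acid to protodesilylate 12 or 13.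

Step 10
Reactants: 13 (1R,2R,3R)-2-(7-methoxy-2-oxo-2H-chromen-8-yl)-1,4-dimethyl-3-(trimethylsilyl)cyclohex-4-ene-1-carbaldehyde
Product: 14 (1R,2R)-2-(7-methoxy-2-oxo-2H-chromen-8-yl)-1,4-dimethylcyclohex-3-ene-1-carbaldehyde
Conditions: CF3CO2H (3 equiv), CH2Cl2, 0 °C, short reaction time; aq. NaHCO3 quench
Reagents that add atoms: none
Why: Protodesilylation of the allylsilane (SE2') puts the proton on C5 to give the tertiary C4 cation stabilised by the C3–Si bond, and loss of the silyl group should deliver the C3=C4 alkene regiospecifically while removing the C3 centre and leaving quaternary C1 and C2 untouched.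

Step 11
Reactants: 14 (1R,2R)-2-(7-methoxy-2-oxo-2H-chromen-8-yl)-1,4-dimethylcyclohex-3-ene-1-carbaldehyde
Product: 15 8-[(1S,6S)-6-ethenyl-3,6-dimethylcyclohex-2-en-1-yl]-7-methoxy-2H-chromen-2-one
Conditions: Ph3PCH3Br, KN(SiMe3)2, THF, 0 °C; then 14, −78 °C to rt
Reagents that add atoms: methyltriphenylphosphonium bromide (as methylenetriphenylphosphorane), C[P+](c1ccccc1)(c1ccccc1)c1ccccc1.[Br-]
Why: Wittig methylenation of the non-enolisable aldehyde should outpace any attack of the ylide on the lactone at low temperature and touches no stereocentre (the descriptor at C1 changes only through the priority rules).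

Step 12
Reactants: 15 8-[(1S,6S)-6-ethenyl-3,6-dimethylcyclohex-2-en-1-yl]-7-methoxy-2H-chromen-2-one; 3 8-iodo-7-methoxy-2H-chromen-2-one
Product: 16 7-methoxy-8-[(E)-2-[(1S,2S)-2-(7-methoxy-2-oxo-2H-chromen-8-yl)-1,4-dimethylcyclohex-3-en-1-yl]ethenyl]-2H-chromen-2-one (target)
Conditions: Pd(OAc)2 (10 mol%), Bu4NCl, NaHCO3, DMF, 80 °C
Reagents that add atoms: none
Why: In this Mizoroki–Heck coupling the aryl group adds to the terminal alkene carbon and β-hydride elimination can only take the benzylic hydrogen because the other neighbour is quaternary, so the E styryl alkene should result, and phosphine-free phase-transfer conditions limit Pd–H migration of the ring alkene.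

**Compound list**

1 | umbelliferone (7-hydroxy-2H-chromen-2-one) | Oc1ccc2ccc(=O)oc2c1 | starting material
2 | 7-hydroxy-8-iodo-2H-chromen-2-one | Oc1ccc2ccc(=O)oc2c1I | intermediate
3 | 8-iodo-7-methoxy-2H-chromen-2-one | COc1ccc2ccc(=O)oc2c1I | intermediate
4 | 7-methoxy-8-(4,4,5,5-tetramethyl-1,3,2-dioxaborolan-2-yl)-2H-chromen-2-one | COc1ccc2ccc(=O)oc2c1B1OC(C)(C)C(C)(C)O1 | intermediate
5 | prop-2-yn-1-ol | C#CCO | starting material
6 | 4-methyl-2,5-dihydro-1,2-oxamagnesole (cyclic alkenylmagnesium alkoxide, not isolated) | CC1=C[Mg]OC1 | intermediate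
7 | (Z)-3-iodo-2-methylprop-2-en-1-ol | I/C=C(/C)CO | intermediate
8 | 8-[(Z)-3-hydroxy-2-methylprop-1-en-1-yl]-7-methoxy-2H-chromen-2-one | COc1ccc2ccc(=O)oc2c1/C=C(/C)CO | intermediate
9 | (Z)-3-(7-methoxy-2-oxo-2H-chromen-8-yl)-2-methylprop-2-enal | COc1ccc2ccc(=O)oc2c1/C=C(/C)C=O | intermediate
10 | 3-methyl-2,5-dihydrothiophene 1,1-dioxide (3-methyl-3-sulfolene) | CC1=CCS(=O)(=O)C1 | starting material
11 | 3-methyl-2-(trimethylsilyl)-2,5-dihydrothiophene 1,1-dioxide (racemic) | CC1=CCS(=O)(=O)C1[Si](C)(C)C | intermediate
12 | (E)-trimethyl(2-methylbuta-1,3-dien-1-yl)silane | C[Si](C)(C)/C=C(\C)C=C | intermediate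
13 | (1R,2R,3R)-2-(7-methoxy-2-oxo-2H-chromen-8-yl)-1,4-dimethyl-3-(trimethylsilyl)cyclohex-4-ene-1-carbaldehyde | O=C[C@]1(C)CC=C(C)[C@H]([Si](C)(C)C)[C@@H]1c1c(OC)ccc2ccc(=O)oc12 | intermediate
14 | (1R,2R)-2-(7-methoxy-2-oxo-2H-chromen-8-yl)-1,4-dimethylcyclohex-3-ene-1-carbaldehyde | O=C[C@]1(C)CCC(C)=C[C@@H]1c1c(OC)ccc2ccc(=O)oc12 | intermediate
15 | 8-[(1S,6S)-6-ethenyl-3,6-dimethylcyclohex-2-en-1-yl]-7-methoxy-2H-chromen-2-one | C=C[C@]1(C)CCC(C)=C[C@@H]1c1c(OC)ccc2ccc(=O)oc12 | intermediate
16 | 7-methoxy-8-[(E)-2-[(1S,2S)-2-(7-methoxy-2-oxo-2H-chromen-8-yl)-1,4-dimethylcyclohex-3-en-1-yl]ethenyl]-2H-chromen-2-one | COc1ccc2ccc(=O)oc2c1/C=C/[C@]1(C)CCC(C)=C[C@@H]1c1c(OC)ccc2ccc(=O)oc12 | target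

**Step count and risks**

Total step count: 12. Longest linear sequence: 9 steps (steps 1, 2, 3, 5, 6, 9, 10, 11, 12).

Steps most likely to fail:

Step 9. The cycloaddition joins two hindered carbons (aryl-bearing β-carbon and silyl-bearing diene terminus) and may be slow. The coumarin carbonyl may hold back the catalyst, the Lewis-acid-bound enal may rotate from Z to E and so feed the C1-epimeric series, and facial selectivity may be poor on this unusual enal. The fallback sets out from 9 and 12 and comes back at 14. The two are combined without any Lewis acid at 12–15 kbar in CH2Cl2 at 40 °C, which should give the racemic adduct F1 with the Z geometry carried over. CF3CO2H as in step 10 then gives the racemic aldehyde F2, and the enantiomers are separated by preparative HPLC on a chiral stationary phase (amylose tris(3,5-dimethylphenylcarbamate)). The (1R,2R) enantiomer is 14 and the route resumes at step 11.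

Step 12. Carbopalladation of the neopentyl-type vinyl group by a di-ortho-substituted arylpalladium species may be slow. That would allow arylation of a coumarin C3=C4 bond, or Pd–H migration of the ring alkene into conjugation with loss of the C2 centre, to compete. The fallback sets out from 14 and comes back at 16, bypassing 15. Takai iodo-olefination (CrCl2, CHI3, THF, 0 °C to rt) should give 8-[(1S,6R)-6-[(E)-2-iodoethenyl]-3,6-dimethylcyclohex-2-en-1-yl]-7-methoxy-2H-chromen-2-one F3 with E geometry. Suzuki–Miyaura coupling of F3 with boronate 4 (Pd(OAc)2, SPhos, K3PO4, 1,4-dioxane–H2O, 50 °C) then forms the aryl–alkenyl bond with retention and gives 16.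

Step 5. Protodeboronation of the di-ortho-substituted, oxygen-flanked boronate may outrun transmetalation. The aqueous base may also open the lactone or erode the Z geometry. The fallback sets out from 5 (through chelate 6) and 3 and comes back at 8. The chelate 6 is quenched with Bu3SnCl instead of iodine to give (Z)-2-methyl-3-(tributylstannyl)prop-2-en-1-ol F4. Base-free Stille coupling of F4 with iodide 3 (Pd(PPh3)4, CuI, DMF, 60 °C) then gives 8 with retention of geometry and without the boronate.

**Further compounds**

F1 | step 9 | racemic 2-(7-methoxy-2-oxo-2H-chromen-8-yl)-1,4-dimethyl-3-(trimethylsilyl)cyclohex-4-ene-1-carbaldehyde (1:1 mixture of 13 and its mirror image) | O=C[C@]1(C)CC=C(C)[C@H]([Si](C)(C)C)[C@@H]1c1c(OC)ccc2ccc(=O)oc12.O=C[C@@]1(C)CC=C(C)[C@@H]([Si](C)(C)C)[C@H]1c1c(OC)ccc2ccc(=O)oc12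
F2 | step 9 | racemic 2-(7-methoxy-2-oxo-2H-chromen-8-yl)-1,4-dimethylcyclohex-3-ene-1-carbaldehyde (1:1 mixture of 14 and its mirror image) | O=C[C@]1(C)CCC(C)=C[C@@H]1c1c(OC)ccc2ccc(=O)oc12.O=C[C@@]1(C)CCC(C)=C[C@H]1c1c(OC)ccc2ccc(=O)oc12
F3 | step 12 | 8-[(1S,6R)-6-[(E)-2-iodoethenyl]-3,6-dimethylcyclohex-2-en-1-yl]-7-methoxy-2H-chromen-2-one | I/C=C/[C@]1(C)CCC(C)=C[C@@H]1c1c(OC)ccc2ccc(=O)oc12
F4 | step 5 | (Z)-2-methyl-3-(tributylstannyl)prop-2-en-1-ol | CCCC[Sn](CCCC)(CCCC)/C=C(/C)CO
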